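**Plan**

1. Ring numbering as in the target: C1 = C(CH3)(CH=CHCl), C2 = CH2, C3 = C(Br)CH2Br, C4 = CHCl, C5 = CH2, C6 = CHCl. The retrosynthesis cuts, in order: both C–Br bonds (Br2 across a C3=CH2 olefin); the Z-olefin (from a chloroalkyne, itself from a C1 acetyl group); C4–Cl (inversion of a C4 allylic alcohol born from a C3–C4 epoxide); and last, in one cut, C6–Cl together with C1–CH3.
2. That last cut is the key step read backwards. Cl+ adds to C6 of a cyclohexene C1=C6 while one methyl of a 2-hydroxyprop-2-yl substituent shifts to C1 (chlorinative semipinacol rearrangement). One anti-stereospecific event makes the quaternary C1, the neopentylic secondary chloride at C6 (out of reach of SN2 chemistry) and the two-carbon arm.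
3. Enabling feature: C1 bears CH3 and a C2 arm, and the chlorine on the adjacent C6 is trans to that CH3. C1(CH3)(C2 arm) is therefore a rearranged C1–C(OH)(CH3)2, and the ten carbons are those of a meta-menthane, i.e. of a meta-disubstituted benzene.
4. Forward: no ring is closed. The cyclohexane is the benzene ring of 3'-methylacetophenone, dearomatised by Birch reduction to a 1,4-diene whose two trisubstituted double bonds, C3=C4 and C1=C6, are exactly the two sites to be functionalised.
5. Stereochemistry: one catalyst-controlled step (Shi epoxidation of C3=C4) fixes the absolute configuration. The epoxide sends Cl+ to the opposite face of C6, the methyl migrates anti to chlorine (C1), C4–O is inverted to C4–Cl, bromide opens the bromonium ion axially at C3, and syn reduction of the chloroalkyne gives the Z-olefin.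

Key step: step 4

Remark: the facial sense of the Shi epoxidation of 4 is assigned from the spiro transition-state model (analogy with 1-substituted cyclohexenes), which calls for the enantiomer of the usual D-fructose-derived ketone; should the sense be opposite, the D-fructose-derived ketone is used and nothing else changes.

**Route**

Step 1
Reactants: 1 1-(3-methylphenyl)ethan-1-one; 2 methylmagnesium bromide
Product: 3 2-(3-methylphenyl)propan-2-ol
Conditions: MeMgBr (1.2 equiv), THF, 0 °C to rt; aq. NH4Cl
Reagents that add atoms: methylmagnesium bromide, C[Mg]Br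
Why: Grignard addition of a methyl nucleophile to the aryl methyl ketone gives the tertiary benzylic alcohol directly; no stereocentre is formed.

Step 2
Reactants: 3 2-(3-methylphenyl)propan-2-ol
Product: 4 2-(5-methylcyclohexa-1,4-dien-1-yl)propan-2-ol
Conditions: Li, NH3(l)/THF, t-BuOH, −78 to −33 °C; NH4Cl
Reagents that add atoms: none
Why: Birch reduction of a meta-dialkylbenzene places the two new hydrogens between and opposite the substituents, so both substituted carbons stay olefinic (C1=C6 and C3=C4), and the benzylic C–O bond should survive because it is present as its lithium alkoxide; no stereocentre is formed.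

Step 3
Reactants: 4 2-(5-methylcyclohexa-1,4-dien-1-yl)propan-2-ol
Product: 5 2-[(1R,6S)-1-methyl-7-oxabicyclo[4.1.0]hept-3-en-3-yl]propan-2-ol
Conditions: ent-Shi ketone (L-fructose series, 30 mol %), Oxone, K2CO3, Bu4NHSO4 (cat.), MeCN/CH2(OMe)2/aq. Na2B4O7–EDTA, 0 °C
Reagents that add atoms: potassium peroxymonosulfate (Oxone), [K+].[O-]S(=O)(=O)OO
Why: Shi asymmetric epoxidation by the chiral dioxirane (spiro transition state) should occur at the methyl-substituted C3=C4 bond, because C1=C6 is shielded and inductively deactivated by the 2-hydroxyprop-2-yl group, and the ketone enantiomer fixes C3 and C4 with oxygen on the face that ends anti to both ring chlorides.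

Step 4
Reactants: 5 2-[(1R,6S)-1-methyl-7-oxabicyclo[4.1.0]hept-3-en-3-yl]propan-2-ol
Product: 6 1-[(1R,3S,4S,6S)-4-chloro-1,3-dimethyl-7-oxabicyclo[4.1.0]heptan-3-yl]ethan-1-one
Conditions: NCS (1.1 equiv), quinuclidine (10 mol %), NaHCO3, CH2Cl2, −30 to 0 °C
Reagents that add atoms: N-chlorosuccinimide, O=C1CCC(=O)N1Cl
Why: Halonium-induced semipinacol rearrangement: the amine-activated Cl+ adds to C6 of the trisubstituted C1=C6 olefin, and as positive charge develops at the tertiary C1 one methyl of the adjacent carbinol carbon migrates to C1 anti-periplanar to the new C6–Cl bond while the hydroxyl oxygen pushes, so that the methyl ketone results. The closest known reaction type is the halogenation/semipinacol rearrangement of 1-cycloalkenyl tertiary carbinols (ring-expanding and aryl-migrating cases, also with chlorine electrophiles). No ring is closed; the step turns the 2-hydroxyprop-2-yl group into the C1 methyl plus the C1 acetyl arm. C6 is controlled by the C3–C4 epoxide, whose C4–O bond stands 1,3 to C6 on the top face so that Cl+ should enter from the opposite face, and C1 is controlled by the mechanism, the methyl arriving on the face opposite to chlorine (Cl trans to CH3, as in the target). The step needs site selectivity, which is secured because C1=C6 is the only olefin in 5, and it needs the 1,2-shift to outrun proton loss from C2, which is favoured because a C–CH3 bond is aligned with the developing cation in every rotamer and the shift leads straight to a protonated ketone. The product is a β-chloro ketone whose ring α-carbon (C1) is quaternary, so it cannot lose HCl by E1cB.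

Step 5
Reactants: 6 1-[(1R,3S,4S,6S)-4-chloro-1,3-dimethyl-7-oxabicyclo[4.1.0]heptan-3-yl]ethan-1-one
Product: 9 (1R,3S,4S,6S)-4-chloro-3-(chloroethynyl)-1,3-dimethyl-7-oxabicyclo[4.1.0]heptane, via enol phosphate 7 (not isolated), via lithium acetylide 8 (not isolated)
Conditions: LDA (1.1 equiv), THF, −78 °C; ClP(O)(OEt)2, −78 to 0 °C; LDA (2.3 equiv), −78 to 0 °C; NCS (1.3 equiv), −78 °C to rt
Reagents that add atoms: N-chlorosuccinimide, O=C1CCC(=O)N1Cl; diethyl chlorophosphate, CCOP(=O)(Cl)OCC (its atoms remain in 7 only)
Why: Enolisation is possible only towards the methyl group because C1 is quaternary, the derived enol phosphate undergoes base-induced elimination to the terminal alkyne (methyl ketone to alkyne through the enol phosphate), and the lithium acetylide is chlorinated by NCS; no stereocentre is touched.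

Step 6
Reactants: 9 (1R,3S,4S,6S)-4-chloro-3-(chloroethynyl)-1,3-dimethyl-7-oxabicyclo[4.1.0]heptane
Product: 10 (1S,4S,5S)-5-chloro-4-(chloroethynyl)-4-methyl-2-methylidenecyclohexan-1-ol
Conditions: Et2AlCl + LiTMP (Et2Al–TMP, 2.5 equiv), toluene, 0 °C; aq. Rochelle salt
Reagents that add atoms: none
Why: Rearrangement of a trisubstituted epoxide to an allylic alcohol by a dialkylaluminium amide proceeds by syn β-elimination in an aluminium-bound cyclic transition state and should take its proton from the C3 methyl (C2 is neopentylic), which gives the C3 exo-methylene and leaves the C4–O bond, hence the C4 configuration, untouched.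

Step 7
Reactants: 10 (1S,4S,5S)-5-chloro-4-(chloroethynyl)-4-methyl-2-methylidenecyclohexan-1-ol
Product: 11 (1S,2S,4R)-2,4-dichloro-1-(chloroethynyl)-1-methyl-5-methylidenecyclohexane
Conditions: Cl3CC(O)CCl3 (3 equiv), PPh3 (1.2 equiv, added last), CH2Cl2, 0 °C
Reagents that add atoms: hexachloroacetone, ClC(Cl)(Cl)C(=O)C(Cl)(Cl)Cl
Why: Appel-type chlorination with hexachloroacetone/PPh3 replaces the hydroxyl of secondary allylic alcohols by SN2 with inversion and without allylic transposition, which turns the C4–O bond (anti to C6–Cl) into the C4–Cl bond cis to C6–Cl; PPh3 is consumed at once by hexachloroacetone and should spare the chloroalkyne.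

Step 8
Reactants: 11 (1S,2S,4R)-2,4-dichloro-1-(chloroethynyl)-1-methyl-5-methylidenecyclohexane
Product: 12 (1S,2S,4R,5S)-5-bromo-5-(bromomethyl)-2,4-dichloro-1-(chloroethynyl)-1-methylcyclohexane
Conditions: Br2 (1.0 equiv), CH2Cl2, −78 °C, dark
Reagents that add atoms: bromine, BrBr
Why: Anti addition of bromine to the 1,1-disubstituted olefin (the electron-poor chloroalkyne should not compete at −78 °C) should give 12 because, in the chair with both ring chlorides equatorial, bromide opens the bromonium ion at the tertiary C3 along the axial trajectory (axial Br cis to the slim axial alkynyl arm, equatorial CH2Br), which is also the more stable C3 epimer, while the equatorial C4–Cl lies near the nodal plane of the C3 p orbital and cannot migrate.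

Step 9
Reactants: 12 (1S,2S,4R,5S)-5-bromo-5-(bromomethyl)-2,4-dichloro-1-(chloroethynyl)-1-methylcyclohexane
Product: 13 (1S,2S,4R,5S)-5-bromo-5-(bromomethyl)-2,4-dichloro-1-[(Z)-2-chloroethenyl]-1-methylcyclohexane
Conditions: KO2CN=NCO2K (excess), AcOH (slow addition), CH2Cl2, rt
Reagents that add atoms: none
Why: Diimide transfers two hydrogens suprafacially to the 1-chloroalkyne (syn reduction of 1-haloalkynes to (Z)-1-haloalkenes), which sets the Z-olefin, and it leaves C–Br and C–Cl bonds alone, no other π bond being present in 12.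

**Compound list**

1 | 1-(3-methylphenyl)ethan-1-one (3'-methylacetophenone) | CC(=O)c1cccc(C)c1 | starting material
2 | methylmagnesium bromide | C[Mg]Br | starting material
3 | 2-(3-methylphenyl)propan-2-ol | Cc1cccc(c1)C(C)(C)O | intermediate
4 | 2-(5-methylcyclohexa-1,4-dien-1-yl)propan-2-ol | CC1=CCC=C(C1)C(C)(C)O | intermediate
5 | 2-[(1R,6S)-1-methyl-7-oxabicyclo[4.1.0]hept-3-en-3-yl]propan-2-ol | CC(C)(O)C1=CC[C@@H]2O[C@]2(C)C1 | intermediate
6 | 1-[(1R,3S,4S,6S)-4-chloro-1,3-dimethyl-7-oxabicyclo[4.1.0]heptan-3-yl]ethan-1-one | CC(=O)[C@]1(C)C[C@@]2(C)O[C@H]2C[C@@H]1Cl | intermediate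
7 | diethyl 1-[(1R,3S,4S,6S)-4-chloro-1,3-dimethyl-7-oxabicyclo[4.1.0]heptan-3-yl]ethenyl phosphate | C=C(OP(=O)(OCC)OCC)[C@]1(C)C[C@@]2(C)O[C@H]2C[C@@H]1Cl | intermediate
8 | lithium [(1R,3S,4S,6S)-4-chloro-1,3-dimethyl-7-oxabicyclo[4.1.0]heptan-3-yl]ethynide | [Li]C#C[C@]1(C)C[C@@]2(C)O[C@H]2C[C@@H]1Cl | intermediate
9 | (1R,3S,4S,6S)-4-chloro-3-(chloroethynyl)-1,3-dimethyl-7-oxabicyclo[4.1.0]heptane | ClC#C[C@]1(C)C[C@@]2(C)O[C@H]2C[C@@H]1Cl | intermediate
10 | (1S,4S,5S)-5-chloro-4-(chloroethynyl)-4-methyl-2-methylidenecyclohexan-1-ol | ClC#C[C@]1(C)CC(=C)[C@@H](O)C[C@@H]1Cl | intermediate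
11 | (1S,2S,4R)-2,4-dichloro-1-(chloroethynyl)-1-methyl-5-methylidenecyclohexane | ClC#C[C@]1(C)CC(=C)[C@H](Cl)C[C@@H]1Cl | intermediate
12 | (1S,2S,4R,5S)-5-bromo-5-(bromomethyl)-2,4-dichloro-1-(chloroethynyl)-1-methylcyclohexane | ClC#C[C@]1(C)C[C@@](Br)(CBr)[C@H](Cl)C[C@@H]1Cl | intermediate
13 | (1S,2S,4R,5S)-5-bromo-5-(bromomethyl)-2,4-dichloro-1-[(Z)-2-chloroethenyl]-1-methylcyclohexane | C[C@@]1(/C=C\Cl)C[C@@](Br)(CBr)[C@H](Cl)C[C@@H]1Cl | target

Total step count: 9
Longest linear sequence: 9 steps (fully linear)

**Steps most likely to fail**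

Step 4 (key step).
- What may go wrong: loss of a proton from C2 of the β-chloro cation (allylic chlorination), opening of the acid-labile epoxide, or delivery of Cl+ syn to the epoxide oxygen may compete with the anti methyl shift.
- Fallback (sets out from 5, returns at 10): the epoxide is opened before the rearrangement, not after it. The rearranging substrate then carries no acid-labile group, and its C4 oxygen, now a silyloxy group 1,3 to C6, should screen the top face more strongly.
- Et2Al–TMP isomerises 5 to the diol (1S)-4-(2-hydroxypropan-2-yl)-6-methylidenecyclohex-3-en-1-ol F1.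
- TESCl/imidazole silylates only the secondary hydroxyl and gives 2-[(4S)-5-methylidene-4-(triethylsilyloxy)cyclohex-1-en-1-yl]propan-2-ol F2. The silyl group also prevents capture of the C1 cation by the C4 oxygen.
- NCS/quinuclidine should then effect the chlorinative methyl shift at the more nucleophilic trisubstituted C1=C6 bond and give 1-[(1S,2S,4S)-2-chloro-1-methyl-5-methylidene-4-(triethylsilyloxy)cyclohexyl]ethan-1-one F3.
- The one-flask sequence of step 5 converts F3 through the enol phosphate diethyl 1-[(1S,2S,4S)-2-chloro-1-methyl-5-methylidene-4-(triethylsilyloxy)cyclohexyl]ethenyl phosphate F4 and the acetylide lithium [(1S,2S,4S)-2-chloro-1-methyl-5-methylidene-4-(triethylsilyloxy)cyclohexyl]ethynide F5 into the chloroalkyne {[(1S,4S,5S)-5-chloro-4-(chloroethynyl)-4-methyl-2-methylidenecyclohexyl]oxy}triethylsilane F6.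
- Buffered fluoride (TBAF/AcOH, THF) removes the silyl group and gives 10.

Step 3.
- What may go wrong: insufficient enantiofacial discrimination by the chiral dioxirane on an alkyl-substituted cyclic trisubstituted olefin, or competing epoxidation of C1=C6.
- Fallback (sets out from 4, returns at 5): resolution instead of asymmetric catalysis.
- Buffered mCPBA epoxidises 4 to the racemate, i.e. 5 together with its enantiomer 2-[(1S,6R)-1-methyl-7-oxabicyclo[4.1.0]hept-3-en-3-yl]propan-2-ol F7.
- A catalytic kinetic resolution by enantioselective lithium amide-mediated epoxide-to-allylic-alcohol rearrangement (chiral diamine-derived lithium amide, DBU as bulk base, THF) consumes F7. It is removed as the more polar diol (1R)-4-(2-hydroxypropan-2-yl)-6-methylidenecyclohex-3-en-1-ol F8, and enantioenriched 5 is left for step 4.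

Step 8.
- What may go wrong: poor facial selectivity in the opening of the bromonium ion at C3 (equatorial instead of axial attack of bromide), which would give the C3 epimer.
- Fallback (sets out from 11, returns at 12): thermodynamic instead of kinetic control.
- The crude dibromide from 11, containing the epimer (1S,2S,4R,5R)-5-bromo-5-(bromomethyl)-2,4-dichloro-1-(chloroethynyl)-1-methylcyclohexane F9, is equilibrated through the bromonium/bromide ion pair (vicinal-dibromide mutarotation: warming in nitromethane, or catalytic ZnBr2 in CH2Cl2). This should funnel F9 into 12, the epimer with equatorial CH2Br and axial Br.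

Further compounds
F1 | step 4 | (1S)-4-(2-hydroxypropan-2-yl)-6-methylidenecyclohex-3-en-1-ol | CC(C)(O)C1=CC[C@H](O)C(=C)C1
F2 | step 4 | 2-[(4S)-5-methylidene-4-(triethylsilyloxy)cyclohex-1-en-1-yl]propan-2-ol | CC(C)(O)C1=CC[C@H](O[Si](CC)(CC)CC)C(=C)C1
F3 | step 4 | 1-[(1S,2S,4S)-2-chloro-1-methyl-5-methylidene-4-(triethylsilyloxy)cyclohexyl]ethan-1-one | CC(=O)[C@]1(C)CC(=C)[C@@H](O[Si](CC)(CC)CC)C[C@@H]1Cl
F4 | step 4 | diethyl 1-[(1S,2S,4S)-2-chloro-1-methyl-5-methylidene-4-(triethylsilyloxy)cyclohexyl]ethenyl phosphate | C=C(OP(=O)(OCC)OCC)[C@]1(C)CC(=C)[C@@H](O[Si](CC)(CC)CC)C[C@@H]1Cl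
F5 | step 4 | lithium [(1S,2S,4S)-2-chloro-1-methyl-5-methylidene-4-(triethylsilyloxy)cyclohexyl]ethynide | [Li]C#C[C@]1(C)CC(=C)[C@@H](O[Si](CC)(CC)CC)C[C@@H]1Cl
F6 | step 4 | {[(1S,4S,5S)-5-chloro-4-(chloroethynyl)-4-methyl-2-methylidenecyclohexyl]oxy}triethylsilane | ClC#C[C@]1(C)CC(=C)[C@@H](O[Si](CC)(CC)CC)C[C@@H]1Cl
F7 | step 3 | 2-[(1S,6R)-1-methyl-7-oxabicyclo[4.1.0]hept-3-en-3-yl]propan-2-ol | CC(C)(O)C1=CC[C@H]2O[C@@]2(C)C1
F8 | step 3 | (1R)-4-(2-hydroxypropan-2-yl)-6-methylidenecyclohex-3-en-1-ol | CC(C)(O)C1=CC[C@@H](O)C(=C)C1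
F9 | step 8 | (1S,2S,4R,5R)-5-bromo-5-(bromomethyl)-2,4-dichloro-1-(chloroethynyl)-1-methylcyclohexane | ClC#C[C@]1(C)C[C@](Br)(CBr)[C@H](Cl)C[C@@H]1Cl
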